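The target is cut through ring B. Its contiguous carbons C14 (quaternary, ring A), C8, C9 (quaternary, next to C5 of oxabicyclic ring D) and C11 are all that joins two independent halves. One iron-hydride operation unites them. Hydrogen-atom transfer to the exocyclic methylene of a ring-A aldehyde gives the C14 radical. This radical adds to C8 of a ring-D (Z)-alkylidene ketone, and the resulting C9 enolate closes onto the C11 aldehyde. Two C–C bonds, ring B and the stereocentres C14, C8 and C9 arise together. The aldehyde comes from a catalytic asymmetric Diels–Alder reaction and an asymmetric allylation, the ketone from a (4+3) cycloaddition. Ring C and the side-chain alkene follow.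

Key step: step 15

Numbering used throughout:
- Ring A = C13–C18.
- Ring B = C8, C9, C11–C14.
- Ring C = C5–C9 (cyclopentane).
- Ring D = C1–C5, C9, C10, with oxygen bridging C3 and C10.
- Methyl groups sit on C4 (two), C10, C13, C14 and C17; the side chain sits on C17.
- In the systematic names of the monocyclic ring-A compounds, C1 = C17, C3 = C13 and C4 = C14.
- In the names of the oxabicycles, C1 = C10, C2 = C9, C3 = C5, C4 = C4 and C5 = C3.

Assumption: the sense of induction in steps 2 and 5 is taken from the parent reactions of these catalysts (2-substituted acroleins; the 2-methylcyclohexanone enolate); both antipodes of both chiral ligands are commercial, so a reversed sense would be met by the mirror-image catalyst without changing the route.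

**Ring-A fragment**

Step 1
Reactants: 1 3-methylbut-3-en-2-one
Product: 2 tert-butyl(dimethyl)[(3-methylbuta-1,3-dien-2-yl)oxy]silane
Conditions: t-BuMe2SiOTf, Et3N, CH2Cl2, 0 °C
Reagents that add atoms: tert-butyldimethylsilyl trifluoromethanesulfonate, CC(C)(C)[Si](C)(C)OS(=O)(=O)C(F)(F)F
Why: Soft enolisation with a silyl triflate and an amine (silyl enol ether formation) can only deprotonate the acetyl CH3, so the 2-silyloxy-3-methyl diene forms as one regioisomer, and the silyl group is robust enough for steps 2 to 4 yet fluoride-labile for step 5.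

Step 2
Reactants: 2 tert-butyl(dimethyl)[(3-methylbuta-1,3-dien-2-yl)oxy]silane; 3 2-methylprop-2-enal (methacrolein)
Product: 4 (1R)-4-[(tert-butyldimethylsilyl)oxy]-1,3-dimethylcyclohex-3-ene-1-carbaldehyde
Conditions: (R)-3,3-diphenyl-1-(2-methylphenyl)tetrahydro-1H,3H-pyrrolo[1,2-c][1,3,2]oxazaborole·HN(SO2CF3)2 (10 mol %), CH2Cl2, −78 °C
Reagents that add atoms: none
Why: Catalytic enantioselective Diels–Alder reaction: the silyloxy group outweighs the methyl group and directs the "para" orientation (formyl-bearing C17 opposite C14, diene methyl on C13), and the protonated oxazaborolidine holds s-trans methacrolein through boron and a formyl C–H···O contact so that a phenyl group covers one face and C17, the only new stereocentre, forms as (R).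

Step 3
Reactants: 4 (1R)-4-[(tert-butyldimethylsilyl)oxy]-1,3-dimethylcyclohex-3-ene-1-carbaldehyde
Product: 5 methyl (2E)-3-[(1R)-4-[(tert-butyldimethylsilyl)oxy]-1,3-dimethylcyclohex-3-en-1-yl]prop-2-enoate
Conditions: Ph3P=CHCO2Me, toluene, 90 °C
Reagents that add atoms: methyl (triphenylphosphoranylidene)acetate, COC(=O)C=P(c1ccccc1)(c1ccccc1)c1ccccc1
Why: Wittig olefination with a stabilised ylide is neutral enough to spare the silyl enol ether, converts the non-enolisable neopentyl aldehyde into the (E)-enoate and brings in the three-carbon stub of the C17 side chain.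

Step 4
Reactants: 5 methyl (2E)-3-[(1R)-4-[(tert-butyldimethylsilyl)oxy]-1,3-dimethylcyclohex-3-en-1-yl]prop-2-enoate
Product: 6 methyl 3-[(1S)-4-[(tert-butyldimethylsilyl)oxy]-1,3-dimethylcyclohex-3-en-1-yl]propanoate
Conditions: H2 (1 atm), Pd/C, EtOAc (trace Et3N), 23 °C
Reagents that add atoms: none
Why: Heterogeneous catalytic hydrogenation saturates the accessible disubstituted enoate, whereas the tetrasubstituted silyl enol ether is too hindered to adsorb, so the masked C13/C14 enolate is kept (the C17 descriptor changes only through the priority rules).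

Step 5
Reactants: 6 methyl 3-[(1S)-4-[(tert-butyldimethylsilyl)oxy]-1,3-dimethylcyclohex-3-en-1-yl]propanoate
Product: 7 methyl 3-[(1S,3S)-1,3-dimethyl-4-oxo-3-(prop-2-en-1-yl)cyclohexyl]propanoate
Conditions: Pd2(dba)3 (2.5 mol %), (R)-4-tert-butyl-2-[2-(diphenylphosphanyl)phenyl]-4,5-dihydro-1,3-oxazole (6 mol %), diallyl carbonate, Bu4N[Ph3SiF2] (1.05 equiv), THF, 25 °C
Reagents that add atoms: diallyl carbonate, C=CCOC(=O)OCC=C
Why: Asymmetric Tsuji-type allylic alkylation of a silyl enol ether: fluoride releases the tetrasubstituted C13=C14 enolate regiospecifically, the π-allylpalladium complex of the chiral phosphinooxazoline allylates it, and since C17 offers only CH3 against CH2R the substrate has no bias of its own, so the (R)-ligand decides the C13 face (arrangement of (R)-2-allyl-2-methylcyclohexanone, allyl trans to the propanoate chain).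

Step 6
Reactants: 7 methyl 3-[(1S,3S)-1,3-dimethyl-4-oxo-3-(prop-2-en-1-yl)cyclohexyl]propanoate
Product: 9 methyl 3-[(1S,3R)-3-(2,2-dimethoxyethyl)-1,3-dimethyl-4-oxocyclohexyl]propanoate, via keto aldehyde 8 (not isolated)
Conditions: O3, CH2Cl2/MeOH, −78 °C; Me2S, −78 → 23 °C; then HC(OMe)3, TsOH·H2O (5 mol %), 23 °C
Reagents that add atoms: ozone, [O-][O+]=O (oxygen of 8); trimethyl orthoformate, COC(OC)OC
Why: Ozonolysis with reductive work-up cleaves the only alkene to the C11 aldehyde, and acid-catalysed acetalisation in the same flask masks it selectively because the C14 ketone next to quaternary C13 is too hindered to ketalise, so two alkenes or two free carbonyl groups never have to be told apart later.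

Step 7
Reactants: 9 methyl 3-[(1S,3R)-3-(2,2-dimethoxyethyl)-1,3-dimethyl-4-oxocyclohexyl]propanoate
Product: 10 methyl 3-[(1S,3R)-3-(2,2-dimethoxyethyl)-1,3-dimethyl-4-methylidenecyclohexyl]propanoate
Conditions: Ph3PCH3Br, KOt-Bu, THF, 0 → 45 °C
Reagents that add atoms: methyltriphenylphosphonium bromide, C[P+](c1ccccc1)(c1ccccc1)c1ccccc1.[Br-]
Why: Wittig methylenation of the only free carbonyl group: the non-stabilised ylide attacks the ketone much faster than the methyl ester, and the acetal is inert to base.

Step 8
Reactants: 10 methyl 3-[(1S,3R)-3-(2,2-dimethoxyethyl)-1,3-dimethyl-4-methylidenecyclohexyl]propanoate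
Product: 11 methyl 3-[(1S,3R)-1,3-dimethyl-4-methylidene-3-(2-oxoethyl)cyclohexyl]propanoate
Conditions: pyridinium p-toluenesulfonate (0.2 equiv), acetone/H2O, 45 °C
Reagents that add atoms: water, O
Why: Mild acid-catalysed acetal hydrolysis frees the aldehyde under conditions too weak to isomerise the exocyclic alkene or to start a carbonyl-ene closure.

**Ring-D fragment**

Step 9
Reactants: 12 3-methylbutan-2-one
Product: 13 3-bromo-3-methylbutan-2-one
Conditions: Br2, AcOH, 23 °C
Reagents that add atoms: bromine, BrBr
Why: Acid-catalysed α-bromination in a non-alcoholic medium runs through the more substituted enol and therefore gives the tertiary bromide.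

Step 10
Reactants: 13 3-bromo-3-methylbutan-2-one; 14 2-methylfuran
Product: 15 (±)-1,4,4-trimethyl-8-oxabicyclo[3.2.1]oct-6-en-3-one
Conditions: 14 (excess), Et3N, CF3CH2OH, 0 → 23 °C
Reagents that add atoms: none
Why: (4+3) cycloaddition of the 1,1-dimethyloxyallyl cation, released from 13 by enolisation and loss of bromide in the ionising fluoroalcohol: its tertiary terminus bonds to the unsubstituted, more nucleophilic furan carbon, so the gem-dimethyl carbon C4 lies next to C3–H and the CH2 (C9) next to C10–Me, and the bridge fixes the relative configuration of C3 and C10.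

Step 11
Reactants: 15 (±)-1,4,4-trimethyl-8-oxabicyclo[3.2.1]oct-6-en-3-one
Product: 16 (±)-1,4,4-trimethyl-8-oxabicyclo[3.2.1]octan-3-one
Conditions: H2 (1 atm), Pd/C, EtOAc, 23 °C
Reagents that add atoms: none
Why: Catalytic hydrogenation of the strained disubstituted alkene leaves the ketone and the ether bridge untouched.

Step 12
Reactants: 16 (±)-1,4,4-trimethyl-8-oxabicyclo[3.2.1]octan-3-one
Product: 17 (1R,5S)-1,4,4-trimethyl-8-oxabicyclo[3.2.1]octan-3-one
Conditions: preparative supercritical-fluid chromatography, amylose tris(3,5-dimethylphenylcarbamate) on silica, CO2/MeOH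
Reagents that add atoms: none
Why: Resolution of the racemate on a chiral stationary phase makes no bond and fixes the absolute configuration of C3 and C10, the wanted antipode being identified by vibrational circular dichroism or by X-ray analysis of a crystalline derivative.

Step 13
Reactants: 17 (1R,5S)-1,4,4-trimethyl-8-oxabicyclo[3.2.1]octan-3-one; 18 3-[(tert-butyldimethylsilyl)oxy]propanal
Product: 19 (1R,5S)-2-{3-[(tert-butyldimethylsilyl)oxy]-1-hydroxypropyl}-1,4,4-trimethyl-8-oxabicyclo[3.2.1]octan-3-one (epimers at C2 and at the carbinol carbon)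
Conditions: LiN(i-Pr)2, THF, −78 °C; 18, −78 °C; AcOH quench
Reagents that add atoms: none
Why: Directed aldol addition: C9 is the only enolisable position because C4 is quaternary, and the configuration of the two new centres is irrelevant since both are erased in step 14.

Step 14
Reactants: 19 (1R,5S)-2-{3-[(tert-butyldimethylsilyl)oxy]-1-hydroxypropyl}-1,4,4-trimethyl-8-oxabicyclo[3.2.1]octan-3-one
Product: 21 (1R,2Z,5S)-2-{3-[(tert-butyldimethylsilyl)oxy]propylidene}-1,4,4-trimethyl-8-oxabicyclo[3.2.1]octan-3-one, via mesylate 20 (not isolated)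
Conditions: MeSO2Cl, Et3N, CH2Cl2, 0 °C; then 1,8-diazabicyclo[5.4.0]undec-7-ene (DBU), 0 → 23 °C
Reagents that add atoms: methanesulfonyl chloride, CS(=O)(=O)Cl (atoms kept only in 20)
Why: Mesylation and base-induced E1cB elimination complete the aldol condensation, and the equilibrating medium should favour the (Z)-isomer because in the (E)-isomer C7 would collide with the in-plane C10 methyl group (allylic 1,3-strain), whereas syn to the carbonyl oxygen it is unhindered.

**Fragment union**

Step 15
Reactants: 11 methyl 3-[(1S,3R)-1,3-dimethyl-4-methylidene-3-(2-oxoethyl)cyclohexyl]propanoate; 21 (1R,2Z,5S)-2-{3-[(tert-butyldimethylsilyl)oxy]propylidene}-1,4,4-trimethyl-8-oxabicyclo[3.2.1]octan-3-one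
Product: 22 ring-B annulation product: trans-fused rings A/B (C13-Me and C14-Me anti) joined spiro at C9 to ring D, C11 carbinol, C5 ketone, CH2CH2OTBS arm on C8, methyl propanoate chain on C17
Conditions: Fe(acac)3 (0.3 equiv), PhSiH3 (2.5 equiv, slow addition), ClCH2CH2Cl/HOCH2CH2OH (10:1), degassed, 0 → 23 °C
Reagents that add atoms: none
Why: Fe(acac)3 and PhSiH3 form a hydride of trivalent iron that transfers a hydrogen atom to the CH2 terminus of the methylene group of 11 (which creates the C14 methyl), the nucleophilic tertiary C14 radical adds to the β-carbon C8 of 21, divalent iron reduces the α-keto radical to the C9 iron enolate, and this adds to the tethered C11 aldehyde. The closest known reaction type is the hydrogen-atom-transfer-initiated radical–polar crossover annulation (Giese addition followed by intramolecular aldol), a formal [4+2] known to give cyclohexanols with adjacent quaternary carbons. Ring B closes in a 6-(enolexo)-exo-trig aldol. C8 and C9 are controlled by the bicycle: both bonds form on the exo face (the side of the oxygen bridge) because the C1–C2 bridge covers the endo face, so C11 ends axial and C8 equatorial on ring D, and the (Z)-geometry turns exo attack into the required C8 configuration, while C11 forms as a carbinol whose configuration is of no consequence. C14 is controlled by ring A: the acceptor should enter axially and anti to the axial CH2CHO arm on C13, which gives the trans A/B fusion with anti methyl groups, but this rests only on the small difference between CH2CHO and CH3 and is the weak point of the step. The step also needs hydrogen-atom transfer to hit the electron-neutral 1,1-disubstituted alkene and not the electron-poor trisubstituted enone (secured by polarity, and by carrying the side chain as an ester instead of a competing trisubstituted alkene), and it needs the aldol to outrun protonation (secured by the six-membered tether and the low protic content).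

**Completion**

Step 16
Reactants: 22 ring-B annulation product
Product: 23 C11 O-phenyl thionocarbonate of 22
Conditions: PhOC(S)Cl, 4-(dimethylamino)pyridine, MeCN, 23 °C
Reagents that add atoms: O-phenyl chlorothionoformate, ClC(=S)Oc1ccccc1
Why: Acylation of the hindered C11 alcohol with an aryl chlorothionoformate under nucleophilic catalysis (first half of a Barton–McCombie deoxygenation) works for either C11 epimer and is too weakly basic at ambient temperature to open the β-hydroxy ketone by retro-aldol cleavage.

Step 17
Reactants: 23 C11 O-phenyl thionocarbonate of 22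
Product: 24 11-deoxy ketone (C11 = CH2; otherwise as 22)
Conditions: Bu3SnH (5 equiv, 0.5 M), PhSeSePh (0.1 equiv), Et3B (0.5 equiv), air, toluene, 23 °C
Reagents that add atoms: none
Why: Barton–McCombie deoxygenation: because the C11 radical lies β to the C5 carbonyl and could undergo a 1,2-acyl shift, the chain is run at ambient temperature and high stannane concentration with PhSeH (formed from PhSeSePh) as a very fast hydrogen donor, so hydrogen abstraction outruns rearrangement.

Step 18
Reactants: 24 11-deoxy ketone
Product: 25 primary alcohol (CH2CH2OH arm on C8)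
Conditions: HF·pyridine, THF, 0 → 23 °C
Reagents that add atoms: none
Why: Fluoride-mediated cleavage of the primary silyl ether under slightly acidic conditions leaves the ester, the ketone and the tertiary ether bridge untouched.

Step 19
Reactants: 25 primary alcohol
Product: 26 primary iodide (CH2CH2I arm on C8)
Conditions: I2, PPh3, imidazole, CH2Cl2, 0 °C
Reagents that add atoms: iodine, II
Why: Appel iodination of the unhindered primary alcohol proceeds by SN2 displacement of the alkoxyphosphonium ion.

Step 20
Reactants: 26 primary iodide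
Product: 27 pentacyclic C5 tertiary alcohol (ring C closed by the C5–C6 bond; C5 configuration open)
Conditions: SmI2 (3 equiv), (Me2N)3PO, THF, −78 → 0 °C
Reagents that add atoms: none
Why: Intramolecular samarium Barbier reaction: divalent samarium reduces the primary iodide and the carbon nucleophile adds to the C5 carbonyl in a 5-exo closure that tolerates the two quaternary neighbours because it is intramolecular, the ester is inert, and the carbinol configuration does not matter since steps 21 and 22 erase it.

Step 21
Reactants: 27 pentacyclic C5 tertiary alcohol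
Product: 28 pentacyclic C5=C6 alkene
Conditions: SOCl2, pyridine, −20 → 0 °C
Reagents that add atoms: none
Why: Dehydration through the chlorosulfite by pyridine-induced E2 elimination: C4 and C9 are quaternary, so only C6 offers β-hydrogen atoms and one alkene can form, and the basic medium suppresses cationic skeletal shifts.

Step 22
Reactants: 28 pentacyclic C5=C6 alkene
Product: 29 pentacyclic methyl ester with (5S)-H (H5 endo, anti to C11; trans C/D fusion)
Conditions: Mn(dpm)3 (dpm = 2,2,6,6-tetramethylheptane-3,5-dionate, 10 mol %), PhSiH3, t-BuOOH, i-PrOH, 23 °C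
Reagents that add atoms: none
Why: Hydrogen-atom-transfer hydrogenation: a manganese hydride delivers hydrogen to C6, and the tertiary C5 radical should take its hydrogen on the endo face, since the exo face is walled by the axial C4 methyl and the axial C11 methylene and exo delivery would push C6 into the pocket above the C1–C2 bridge, which sets C5.

Step 23
Reactants: 29 pentacyclic methyl ester
Product: 30 pentacyclic aldehyde (CH2CH2CHO on C17)
Conditions: i-Bu2AlH (1.1 equiv), CH2Cl2, −78 °C; aq. potassium sodium tartrate
Reagents that add atoms: none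
Why: Partial reduction of the only remaining carbonyl group: the tetrahedral aluminium hemiacetal is stable at −78 °C and collapses to the aldehyde only on work-up.

Step 24
Reactants: 30 pentacyclic aldehyde
Product: 31 target CNP0284367.1, (3S,5S,8R,9R,10R,13S,14R,17R) in the numbering used here
Conditions: i-PrPPh3I, n-BuLi, THF, 0 °C; then 30, −78 → 23 °C
Reagents that add atoms: isopropyltriphenylphosphonium iodide, CC(C)[P+](c1ccccc1)(c1ccccc1)c1ccccc1.[I-]
Why: Wittig olefination with the non-stabilised isopropylidene ylide gives the trisubstituted alkene, which has no E/Z issue, and completes the 4-methylpent-3-enyl chain last so that it never meets the hydrogen-atom-transfer or hydrogenation steps.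

**Compound list**

1 | 3-methylbut-3-en-2-one | CC(=O)C(C)=C | starting material
2 | tert-butyl(dimethyl)[(3-methylbuta-1,3-dien-2-yl)oxy]silane | C=C(C)C(=C)O[Si](C)(C)C(C)(C)C | intermediate
3 | 2-methylprop-2-enal | CC(=C)C=O | starting material
4 | (1R)-4-[(tert-butyldimethylsilyl)oxy]-1,3-dimethylcyclohex-3-ene-1-carbaldehyde | O=C[C@]1(C)CCC(O[Si](C)(C)C(C)(C)C)=C(C)C1 | intermediate
5 | methyl (2E)-3-[(1R)-4-[(tert-butyldimethylsilyl)oxy]-1,3-dimethylcyclohex-3-en-1-yl]prop-2-enoate | COC(=O)/C=C/[C@]1(C)CCC(O[Si](C)(C)C(C)(C)C)=C(C)C1 | intermediate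
6 | methyl 3-[(1S)-4-[(tert-butyldimethylsilyl)oxy]-1,3-dimethylcyclohex-3-en-1-yl]propanoate | COC(=O)CC[C@]1(C)CCC(O[Si](C)(C)C(C)(C)C)=C(C)C1 | intermediate
7 | methyl 3-[(1S,3S)-1,3-dimethyl-4-oxo-3-(prop-2-en-1-yl)cyclohexyl]propanoate | COC(=O)CC[C@]1(C)CCC(=O)[C@@](C)(CC=C)C1 | intermediate
8 | methyl 3-[(1S,3R)-1,3-dimethyl-4-oxo-3-(2-oxoethyl)cyclohexyl]propanoate | COC(=O)CC[C@]1(C)CCC(=O)[C@@](C)(CC=O)C1 | intermediate
9 | methyl 3-[(1S,3R)-3-(2,2-dimethoxyethyl)-1,3-dimethyl-4-oxocyclohexyl]propanoate | COC(=O)CC[C@]1(C)CCC(=O)[C@@](C)(CC(OC)OC)C1 | intermediate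
10 | methyl 3-[(1S,3R)-3-(2,2-dimethoxyethyl)-1,3-dimethyl-4-methylidenecyclohexyl]propanoate | COC(=O)CC[C@]1(C)CCC(=C)[C@@](C)(CC(OC)OC)C1 | intermediate
11 | methyl 3-[(1S,3R)-1,3-dimethyl-4-methylidene-3-(2-oxoethyl)cyclohexyl]propanoate | COC(=O)CC[C@]1(C)CCC(=C)[C@@](C)(CC=O)C1 | intermediate
12 | 3-methylbutan-2-one | CC(C)C(C)=O | starting material
13 | 3-bromo-3-methylbutan-2-one | CC(=O)C(C)(C)Br | intermediate
14 | 2-methylfuran | Cc1ccco1 | starting material
15 | (±)-1,4,4-trimethyl-8-oxabicyclo[3.2.1]oct-6-en-3-one (both enantiomers) | O=C1C[C@@]2(C)C=C[C@H](O2)C1(C)C.O=C1C[C@]2(C)C=C[C@@H](O2)C1(C)C | intermediate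
16 | (±)-1,4,4-trimethyl-8-oxabicyclo[3.2.1]octan-3-one (both enantiomers) | O=C1C[C@@]2(C)CC[C@H](O2)C1(C)C.O=C1C[C@]2(C)CC[C@@H](O2)C1(C)C | intermediate
17 | (1R,5S)-1,4,4-trimethyl-8-oxabicyclo[3.2.1]octan-3-one | O=C1C[C@@]2(C)CC[C@H](O2)C1(C)C | intermediate
18 | 3-[(tert-butyldimethylsilyl)oxy]propanal | O=CCCO[Si](C)(C)C(C)(C)C | starting material
19 | (1R,5S)-2-{3-[(tert-butyldimethylsilyl)oxy]-1-hydroxypropyl}-1,4,4-trimethyl-8-oxabicyclo[3.2.1]octan-3-one (epimers at C2 and carbinol) | O=C1C(C(O)CCO[Si](C)(C)C(C)(C)C)[C@@]2(C)CC[C@H](O2)C1(C)C | intermediate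
20 | methanesulfonate of 19 | O=C1C(C(OS(C)(=O)=O)CCO[Si](C)(C)C(C)(C)C)[C@@]2(C)CC[C@H](O2)C1(C)C | intermediate
21 | (1R,2Z,5S)-2-{3-[(tert-butyldimethylsilyl)oxy]propylidene}-1,4,4-trimethyl-8-oxabicyclo[3.2.1]octan-3-one | O=C1/C(=C\CCO[Si](C)(C)C(C)(C)C)[C@@]2(C)CC[C@H](O2)C1(C)C | intermediate
22 | ring-B annulation product (rings A/B trans-fused, spiro at C9 to ring D, C11-OH, C5 ketone, C8 silyloxyethyl arm, C17 methyl propanoate chain) | COC(=O)CC[C@]1(C)CC[C@]2(C)[C@@H](CCO[Si](C)(C)C(C)(C)C)[C@]3(C(O)C[C@@]2(C)C1)C(=O)C(C)(C)[C@@H]4CC[C@@]3(C)O4 | intermediate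
23 | C11 O-phenyl thionocarbonate of 22 | COC(=O)CC[C@]1(C)CC[C@]2(C)[C@@H](CCO[Si](C)(C)C(C)(C)C)[C@]3(C(OC(=S)Oc5ccccc5)C[C@@]2(C)C1)C(=O)C(C)(C)[C@@H]4CC[C@@]3(C)O4 | intermediate
24 | 11-deoxy ketone | COC(=O)CC[C@]1(C)CC[C@]2(C)[C@@H](CCO[Si](C)(C)C(C)(C)C)[C@]3(CC[C@@]2(C)C1)C(=O)C(C)(C)[C@@H]4CC[C@@]3(C)O4 | intermediate
25 | primary alcohol (C6-OH) | COC(=O)CC[C@]1(C)CC[C@]2(C)[C@@H](CCO)[C@]3(CC[C@@]2(C)C1)C(=O)C(C)(C)[C@@H]4CC[C@@]3(C)O4 | intermediate
26 | primary iodide (C6-I) | COC(=O)CC[C@]1(C)CC[C@]2(C)[C@@H](CCI)[C@]3(CC[C@@]2(C)C1)C(=O)C(C)(C)[C@@H]4CC[C@@]3(C)O4 | intermediate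
27 | pentacyclic C5 tertiary alcohol (C5 open) | COC(=O)CC[C@]1(C)CC[C@]2(C)[C@H]3CCC4(O)C(C)(C)[C@@H]5CC[C@@](C)(O5)[C@@]43CC[C@@]2(C)C1 | intermediate
28 | pentacyclic C5=C6 alkene | COC(=O)CC[C@]1(C)CC[C@]2(C)[C@H]3CC=C4C(C)(C)[C@@H]5CC[C@@](C)(O5)[C@@]43CC[C@@]2(C)C1 | intermediate
29 | pentacyclic methyl ester, (5S)-H | COC(=O)CC[C@]1(C)CC[C@]2(C)[C@H]3CC[C@H]4C(C)(C)[C@@H]5CC[C@@](C)(O5)[C@@]43CC[C@@]2(C)C1 | intermediate
30 | pentacyclic aldehyde | O=CCC[C@]1(C)CC[C@]2(C)[C@H]3CC[C@H]4C(C)(C)[C@@H]5CC[C@@](C)(O5)[C@@]43CC[C@@]2(C)C1 | intermediate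
31 | CNP0284367.1 | CC(C)=CCC[C@]1(C)CC[C@]2(C)[C@H]3CC[C@H]4C(C)(C)[C@@H]5CC[C@@](C)(O5)[C@@]43CC[C@@]2(C)C1 | target

**Step count**

Total step count: 24.
Longest linear sequence: 18 (steps 1–8 and 15–24).

**Steps most likely to fail**

Step 15. The C14 radical may be attacked with poor facial selectivity. The C9 enolate may also be protonated before ring closure, or the alkene may simply be reduced.

The fallback separates the radical event from the polar event. It sets out from 10 and 21 and returns at 22.
- Acetal 10, with its aldehyde still masked, is coupled with 21 under Fe(acac)3/PhSiH3 in EtOH at 60 °C (reductive olefin coupling with protonation of the enolate). This gives the ring-B-open keto acetal F1, whose C14 epimers can be separated at this stage.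
- Pyridinium p-toluenesulfonate in wet acetone frees the keto aldehyde F2.
- A reversible base-catalysed aldol (NaOMe, MeOH, 0 → 23 °C) closes ring B to 22. The hindered C5 carbonyl is no acceptor, and C9 is the only enolisable position of the ketone.

Step 17. The C11 radical may migrate the C5 acyl group (1,2-acyl shift with enlargement of ring D) in competition with hydrogen abstraction.

The fallback avoids any radical at C11. It sets out from 22 and returns at 24.
- Methyl N-(triethylammoniosulfonyl)carbamate in toluene at 80 °C removes the C11 hydroxyl by syn-elimination. Only C12 carries β-hydrogen, so the product is the C11=C12 alkene F3.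
- Hydrogenation (H2 under pressure, Pd/C, EtOAc) saturates it to 24.

Step 22. Hydrogen may be delivered to the exo face of the C5 radical, which would give the cis C/D fusion. Hydrogen-atom transfer to the hindered alkene may also be sluggish.

The fallback replaces the radical hydrogenation by surface-mediated syn addition. Alkene 28 is hydrogenated over PtO2 (H2 under pressure, EtOAc/AcOH), where adsorption should take place on the open face that carries H8, away from ring B and the axial C4 methyl. It sets out from 28, returns at 29 and makes no new compound F0.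

**Further compounds**

F1 | step 15 | ring-B-open keto acetal (C8–C14 bond made, C9–H epimers) | COC(=O)CC[C@]1(C)CC[C@](C)([C@@H](CCO[Si](C)(C)C(C)(C)C)C2C(=O)C(C)(C)[C@@H]3CC[C@@]2(C)O3)[C@@](C)(CC(OC)OC)C1
F2 | step 15 | ring-B-open keto aldehyde | COC(=O)CC[C@]1(C)CC[C@](C)([C@@H](CCO[Si](C)(C)C(C)(C)C)C2C(=O)C(C)(C)[C@@H]3CC[C@@]2(C)O3)[C@@](C)(CC=O)C1
F3 | step 17 | C11=C12 alkene | COC(=O)CC[C@]1(C)CC[C@]2(C)[C@@H](CCO[Si](C)(C)C(C)(C)C)[C@]3(C=C[C@@]2(C)C1)C(=O)C(C)(C)[C@@H]4CC[C@@]3(C)O4
F0 | step 22 | none | none
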